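The numbers of this flask are made up; the rest is arithmetic.

In the first seconds of this flask each turnover of E with X gives a J, and what I reckoned from was where that J goes at that moment.

E 46 mM; time 40 s

    E + X → J + G (k1 = 12.4 L mol⁻¹ s⁻¹)
    E + J ⇌ E.J, settled at all times (K2 = 4700 L mol⁻¹)
    X + J ⇌ X.J, settled at all times (K3 = 68000 L mol⁻¹)

- the equivalents of X at which the part of the E that has reacted at 40 s is just 50%

- J is meant together with its E.J
- the amount of X is what is sought; it is there from the start
- what has gone from E into another species counts as reacted, even if it can come back
- run time (flask): 40 s

I built the flask up one step at a time. With the main step alone, each E that reacts takes one X, so half of the E asks for 0.5 equiv of X. The run is long enough for that: with E at half its charge, X has a half-life of 2.43 s, shorter than the 40 s of the run. Adding X.J, each J also holds an X, so while that lasts a turnover costs two X and the same half of E asks for 1 equiv.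

Adding E.J brings in the pull on J: the constant of X.J times cX, over the constant of E.J times cE. It is the ratio of the two constants, the preference 14.5, times cX/cE. For a charge near a quarter of the E, the pull starts at 3.62, so 78.3% of the J goes to X. At that start cX falls by 1.47 for each one of cE, so the pull drifts down. By my balance it crosses 1 early, with cE still near 36.8 mM and cX near 2.54 mM. Below that J goes to E, X.J hands back its X, and X, the limiting reagent, goes through the main step. Each X charged then takes two E, one into G and one held as E.J. My number was 0.250 equiv.

The forecast gave 0.28 equiv, above my number, reasoning that “each turnover tends to use up a second X until free X runs nearly dry and J starts pulling E into E.J”.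

The simulation gave 0.272 equiv, so in this flask each X charged accounted for 1.84 E. At 40.0 s the half-life of X by the main step was 2.4 s, short against the 40 s of the run. Free X then stood at 0.653% of its charge and E at half of its own, which puts the pull on J at 0.0513.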